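## The problem

The target is a 5,7,3',4'-tetrahydroxyisoflavone. Benzene ring A is fused through C4a and C8a to the 4-pyranone ring C (O1, C2, C3, C4), and catechol ring B sits on C3. Ring A has no free position: oxygen at C5, C7 and C8a, carbon at C4a, C6 and C8. The two C5 side chains, prenyl at C6 and 2-hydroxy-3-methylbut-3-enyl at C8, flank the C7 oxygen in nearly equivalent sites and must be told apart. The only stereocentre is C2'' of the C8 chain (R, a secondary allylic alcohol). It is separated from the flat core by a CH2 group, so nothing in the molecule can control it and it must come from a reagent or catalyst. The prenyl alkene and the 1,1-disubstituted alkene lie ortho to phenols and cyclise onto them under acid; the allylic alcohol can ionise, the catechol is oxidised easily, and C2 of the chromone is opened by hard nucleophiles and strong bases. Four phenols therefore need one protecting group that survives fluoride, palladium, osmium and chromium chemistry and leaves under mild conditions. The feature that invites the key step is the C8a(O1)–C4a(C4) pair on neighbouring ring A carbons with the C5 oxygen next to C4a. This is the pattern left when a carboxylate adds to a 3-alkoxyaryne and its acyl group moves to the ortho carbon, so one carboxyl group can supply both O1 and C4.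

## Retrosynthesis

Atom labels: chromone numbering for the core, C1''–C4'' for the C8 chain, C1''' onward for the prenyl group.

**26 from 25.** The four aryl O–CH2OMe bonds are cut last. MOM is chosen because benzyl needs hydrogenolysis (alkenes) and methyl needs boron halides (cyclisation of prenyl onto OH), while silyl ethers would not survive fluoride in the aryne step. The forward step asks for acetal cleavage at an acidity below that which protonates the alkenes.

**25 from 24.** The C6–C1''' bond is cut to the aryl bromide 24 and a prenylstannane. The prenyl group goes on last because its trisubstituted alkene would not survive the osmium step that builds the C8 chain. The bromide is the less reactive of the two halogen handles, so it is the one that remains.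

**24 from 23.** The C2''–C3'' bond is cut to aldehyde 23 and 2-bromopropene. This makes the stereocentre in the bond-forming step under catalyst control and gives the allylic alcohol directly. The neighbouring cut, C8–C1'' with a ready-made chiral fragment, was rejected: a β-oxygenated alkyl metal eliminates, and an aryl metal with an isopropenyl oxirane opens in the SN2' sense and would endanger the chromone. The cut through a C–O bond of an epoxide is Alternative 1. Precursor 23 is achiral.

**23 from 21 and 20.** The aldehyde comes from the terminal alkene of the 8-allyl compound 21 by oxidative cleavage, and 21 from the C8–I bond of dihalide 20 by allyl transfer. The forward coupling must touch the iodide and leave the bromide.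

**20 from 19 and 18.** The C8–I and C6–Br bonds are cut in that order. In 5-O-alkylated 5,7-dioxygenated chromones the first halogen enters at C8, and the second then has only C6 left on ring A. Iodine first and bromine second fixes the order of the later couplings. Precursor 18 has no substituent at C6 or C8.

**18 from 8 and 15 (key disconnection).** O1–C8a, C4–C4a and O1–C2 are cut together. Ring A becomes 3,5-bis(methoxymethoxy)benzyne, released from silyl triflate 8, and the rest becomes the β-methoxyacrylic acid 15, which carries ring B, C2, C3, C4 and O1. The classical neighbour, acylation of phloroglucinol to a deoxybenzoin and one-carbon insertion, is shorter but gives the free pentahydroxy compound and leaves the chelated 5-OH to be protected afterwards. The aryne cut forms three bonds in one operation from two fully protected fragments and delivers 18 ready for halogenation. The forward reaction needs regioselective addition to the aryne, which the alkoxy group at the future C5 provides.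

**8 from 6, 3, 2 and 1.** The triflate and C–Si bonds are cut back to the carbamate 3 of phenol 2; the carbamate directs lithiation to the position between itself and an OMOM group and is then exchanged for triflate. Phenol 2 comes from phloroglucinol 1 by twofold acetal formation.

**15 from 14, 11, 12, 10 and 9.** The acid is the saponified ester 14. Its C2 carbon (C3 of the acrylate) comes from methyl formate 12 by formylation of arylacetate 11 and O-methylation. Ester 11 is the protected methyl ester 10 of 3,4-dihydroxyphenylacetic acid 9.

## Roads not taken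

**Alternative 1:** Shi epoxidation of a lone C8 prenyl group. The cut is at the C8 side chain: the allylic alcohol is traced to the (R)-epoxide A2, 6-bromo-8-{[(R)-3,3-dimethyloxiran-2-yl]methyl}-5,7-bis(methoxymethoxy)-3-[3,4-bis(methoxymethoxy)phenyl]chromen-4-one, and this to the 6-bromo-8-prenyl isoflavone A1. In the forward step the dioxirane from a fructose-derived ketone and KHSO5 epoxidises the one prenyl alkene of A1.
- Merits: epoxidation of trisubstituted alkenes by this catalyst is among the most dependable enantioselective oxidations, its sense is predictable, both C5 units come from one stannane, and no sensitive aldehyde is handled.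
- Weak points: A2 must still be isomerised to the allylic alcohol by proton loss from a methyl group. The amide bases that do this attack C2 of the chromone, and Lewis acids invite the C7 oxygen to close a furan or pyran ring; trivalent titanium (Cp2TiCl) is the most plausible reagent but is untried next to a chromone. The buffered basic oxidant is also a concern for ring C. The road needs the same dihalide 20 and the same order of couplings, so it saves no step.
- Comparison: in reliability of the stereo-inducing step this road is better than the chosen one. The chosen plan sets against it that the alcohol arises directly in the C–C bond formation, with no question of which way an epoxide opens. Alternative 1 says nothing about ring C and could be grafted onto 20.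

**Alternative 2:** Ring A by Dieckmann closure on a preformed pyranone. The cut is the C5–C6 bond. The precursor is pyranone ester A3, methyl 5-[3,4-bis(methoxymethoxy)phenyl]-4-oxopyran-3-carboxylate carrying at C6 of the pyranone a chain with the future C8 (bearing the silylated (R) side chain), the C7 ketone and the C6 methylene that carries prenyl. With KOtBu the C6 enolate attacks the ester to give A4, the 5,7-dihydroxy arene with the C8 alcohol as its TBS ether and ring B as bis-MOM ether.
- Merits: the positions of both side chains are fixed by construction, with no halogenation, no tin and no differentiation of C6 from C8.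
- Weak points: A3 is a long linear assembly. The proton on the future C8 is more acidic than the C6 methylene that must attack, the pyranone is itself a Michael acceptor towards alkoxide, and the C8 stereocentre of A3 is lost on aromatisation, so effort spent there is wasted.
- Comparison: Alternative 2 is better in regiocontrol on ring A. The chosen plan sets against it a convergent one-step entry to the core from two simple fragments and a late, modular introduction of the side chains.

**Alternative 3:** Ring C by carbene-catalysed crossed benzoin umpolung. The cut is the C3–C4 bond. Aldehyde A5, 2-{2-[3,4-bis(methoxymethoxy)phenyl]-2-oxoethoxy}-4,6-bis(methoxymethoxy)benzaldehyde, is turned by a triazolium-derived carbene into an acyl anion equivalent that adds to the tethered ketone and gives racemic 3-hydroxychromanone A6.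
- Merits: this closure is established for 3-hydroxychroman-4-ones, is metal-free and mild, and A5 is made by simple O-alkylation; the count to an isoflavone of the type of 18 is about six operations against nine in the chosen plan.
- Weak points: A6 has the wrong oxidation pattern and must lose water across C2–C3. The acid or sulfonylating conditions for this endanger the 5-OMOM group and can trigger a 1,2-aryl shift of the tertiary ketol. The stereocentre made in the key step is destroyed.
- Comparison: in step count to the core Alternative 3 is as good or better. The chosen plan sets against it that ring C arises at the final oxidation level with no redox or dehydration adjustment. Both roads need the same end game.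

Key step: step 9

Remark on the chemistry: the descriptor at the carbinol carbon corresponds to (R) (OH > isopropenyl > CH2Ar > H). In step 14 the ligand antipode used is the one that sends the alkenyl group to the Si face of the aldehyde, which gives (R); the sense is to be checked by Mosher ester analysis of 24 before scale-up.

## Route

Step 1
Reactants: 1 phloroglucinol
Product: 2 3,5-bis(methoxymethoxy)phenol
Conditions: MOMCl (2.0 equiv), iPr2NEt (2.2 equiv), DMF, 0 °C to rt; chromatography
Reagents that add atoms: chloromethyl methyl ether, COCCl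
Why: O-alkylation of the phenol by the α-chloro ether (acetal formation); with two equivalents the bis-ether is the main part of a statistical mixture and is separated from mono- and tris-ethers, acceptable at the first step on a commodity phenol.

Step 2
Reactants: 2 3,5-bis(methoxymethoxy)phenol
Product: 3 3,5-bis(methoxymethoxy)phenyl N-isopropylcarbamate
Conditions: iPrNCO (1.2 equiv), Et3N (0.2 equiv), CH2Cl2, rt
Reagents that add atoms: isopropyl isocyanate, CC(C)N=C=O
Why: Base-catalysed addition of the phenol to the isocyanate; the secondary carbamate is a strong ortho director that can later be removed under mild base.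

Step 3
Reactants: 3 3,5-bis(methoxymethoxy)phenyl N-isopropylcarbamate
Product: 6 3,5-bis(methoxymethoxy)-2-(trimethylsilyl)phenyl N-isopropylcarbamate, via N-TBS carbamate 4 (not isolated), via N-TBS 2-TMS carbamate 5 (not isolated)
Conditions: TBSOTf (1.1 equiv), TMEDA (1.1 equiv), Et2O, 0 °C to rt; n-BuLi (2.2 equiv), TMEDA (2.2 equiv), −78 °C; TMSCl (3 equiv), −78 °C to rt; aq. NH4Cl, MeOH
Reagents that add atoms: chlorotrimethylsilane, C[Si](C)(C)Cl
Why: Directed ortho-metalation: N-silylation masks the N–H, and lithiation goes to the position flanked by the carbamate and an OMOM group, because the carbamate outranks MOM as a director and this site occurs twice. The aryllithium is silylated and the N–Si bond is hydrolysed on work-up.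

Step 4
Reactants: 6 3,5-bis(methoxymethoxy)-2-(trimethylsilyl)phenyl N-isopropylcarbamate
Product: 8 3,5-bis(methoxymethoxy)-2-(trimethylsilyl)phenyl trifluoromethanesulfonate, via silyl phenol 7 (not isolated)
Conditions: DBU (1.5 equiv), Et2NH (1.5 equiv), MeCN, 40 °C; then PhNTf2 (1.5 equiv), rt
Reagents that add atoms: N-phenylbis(trifluoromethanesulfonimide), O=S(=O)(N(c1ccccc1)S(=O)(=O)C(F)(F)F)C(F)(F)F
Why: E1cB cleavage of the secondary carbamate (isopropyl isocyanate is expelled and trapped by Et2NH) gives the phenoxide of 7, which is triflated in the same pot; this is the standard carbamate route to ortho-silylaryl triflates.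

Step 5
Reactants: 9 3,4-dihydroxyphenylacetic acid
Product: 10 methyl 3,4-dihydroxyphenylacetate
Conditions: MeOH, H2SO4 (cat.), reflux
Reagents that add atoms: methanol, CO
Why: Fischer esterification; the phenols are untouched.

Step 6
Reactants: 10 methyl 3,4-dihydroxyphenylacetate
Product: 11 methyl [3,4-bis(methoxymethoxy)phenyl]acetate
Conditions: MOMCl (2.5 equiv), iPr2NEt (3 equiv), CH2Cl2, 0 °C to rt
Reagents that add atoms: chloromethyl methyl ether, COCCl
Why: Twofold O-alkylation of the catechol with the α-chloro ether under amine base; the ester is inert.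

Step 7
Reactants: 11 methyl [3,4-bis(methoxymethoxy)phenyl]acetate; 12 methyl formate
Product: 14 methyl (E)-2-[3,4-bis(methoxymethoxy)phenyl]-3-methoxyacrylate, via sodium hydroxymethylene enolate 13 (not isolated)
Conditions: NaH (2.2 equiv), HCO2Me (5 equiv), THF, 0 °C to rt; then Me2SO4 (1.5 equiv), DMF, rt
Reagents that add atoms: dimethyl sulfate, COS(=O)(=O)OC
Why: Crossed Claisen condensation of the arylacetate enolate with methyl formate, then O-methylation of the enolate, the usual route to 2-aryl-3-methoxyacrylates. The more stable (E) isomer is expected, and the geometry does not matter for the later ring closure.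

Step 8
Reactants: 14 methyl (E)-2-[3,4-bis(methoxymethoxy)phenyl]-3-methoxyacrylate
Product: 15 (E)-2-[3,4-bis(methoxymethoxy)phenyl]-3-methoxyacrylic acid
Conditions: LiOH·H2O (3 equiv), THF–MeOH–H2O, 40 °C; then 1 M HCl to pH 3–4, 0 °C
Reagents that add atoms: lithium hydroxide (hydroxide oxygen), [Li+].[OH-]
Why: Saponification of the ester; the cold, brief acidification keeps the enol ether and the MOM acetals intact.

Step 9
Reactants: 8 3,5-bis(methoxymethoxy)-2-(trimethylsilyl)phenyl trifluoromethanesulfonate; 15 (E)-2-[3,4-bis(methoxymethoxy)phenyl]-3-methoxyacrylic acid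
Product: 18 5,7-bis(methoxymethoxy)-3-[3,4-bis(methoxymethoxy)phenyl]-4H-chromen-4-one, via 3,5-bis(methoxymethoxy)benzyne 16 (not isolated), via ortho-hydroxyaryl enone 17 (not isolated)
Conditions: 8 (1.5 equiv), CsF (4 equiv), THF, 125 °C (sealed vessel), 24 h
Reagents that add atoms: none
Why: Fluoride attacks silicon in 8 and triflate leaves, giving aryne 16; the cesium carboxylate of 15 adds through oxygen to the aryne carbon remote from the neighbouring OMOM group, because the negative charge then develops on the carbon next to the electron-withdrawing C–O bond. That aryl anion attacks the ester carbonyl beside it through a four-membered intermediate, which opens to the ortho-acyl phenoxide 17; this is the known fluoride-induced insertion of arynes into the C–O bond of carboxylic acids. The phenoxide then adds to the β-carbon of the β-methoxy enone in a 6-endo-trig oxa-Michael step and methoxide is expelled, closing ring C as the pyranone; the closest known cases are the one-pot formation of chroman-4-ones from cinnamic acids and of chromones from alkynoic acids under these conditions, and the classical closure of 2-hydroxyaryl β-amino enones to isoflavones. The β-methoxyacrylic acid is a new partner for this known reaction, but each elementary step has precedent. No stereocentre is formed. The step needs regioselective addition to the unsymmetrical aryne, secured by the alkoxy group at the future C5, and attack by the carboxylate in preference to the enol ether alkene, secured by the anionic oxygen nucleophile and the excess of 8. The acid oxygen becomes O1, the carboxyl carbon C4, and the acrylate carbons C3 and C2.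

Step 10
Reactants: 18 5,7-bis(methoxymethoxy)-3-[3,4-bis(methoxymethoxy)phenyl]-4H-chromen-4-one
Product: 19 8-iodo-5,7-bis(methoxymethoxy)-3-[3,4-bis(methoxymethoxy)phenyl]-4H-chromen-4-one
Conditions: NIS (1.1 equiv), DMF, rt, dark
Reagents that add atoms: N-iodosuccinimide, O=C1CCC(=O)N1I
Why: Electrophilic aromatic iodination; in 5-O-alkyl 5,7-dioxygenated chromones C8 (para to the C5 oxygen and flanked by only one acetal) reacts before C6, and the trioxygenated ring A is far more nucleophilic than the dioxygenated ring B.

Step 11
Reactants: 19 8-iodo-5,7-bis(methoxymethoxy)-3-[3,4-bis(methoxymethoxy)phenyl]-4H-chromen-4-one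
Product: 20 6-bromo-8-iodo-5,7-bis(methoxymethoxy)-3-[3,4-bis(methoxymethoxy)phenyl]-4H-chromen-4-one
Conditions: NBS (1.1 equiv), DMF, 0 °C to rt
Reagents that add atoms: N-bromosuccinimide, O=C1CCC(=O)N1Br
Why: Electrophilic bromination at C6, the only open position of ring A, still activated by three oxygens; one equivalent at low temperature limits attack on ring B.

Step 12
Reactants: 20 6-bromo-8-iodo-5,7-bis(methoxymethoxy)-3-[3,4-bis(methoxymethoxy)phenyl]-4H-chromen-4-one
Product: 21 8-allyl-6-bromo-5,7-bis(methoxymethoxy)-3-[3,4-bis(methoxymethoxy)phenyl]-4H-chromen-4-one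
Conditions: allylSnBu3 (1.2 equiv), Pd(PPh3)4 (5 mol%), DMF, 70 °C
Reagents that add atoms: allyltributylstannane, C=CC[Sn](CCCC)(CCCC)CCCC
Why: Stille coupling; zerovalent palladium inserts into the C8–I bond much faster than into the C6–Br bond, which is also shielded by two ortho acetals, and the neutral conditions spare the chromone.

Step 13
Reactants: 21 8-allyl-6-bromo-5,7-bis(methoxymethoxy)-3-[3,4-bis(methoxymethoxy)phenyl]-4H-chromen-4-one
Product: 23 2-{6-bromo-5,7-bis(methoxymethoxy)-3-[3,4-bis(methoxymethoxy)phenyl]-4-oxo-4H-chromen-8-yl}acetaldehyde, via diol 22 (not isolated)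
Conditions: OsO4 (2 mol%), NaIO4 (4 equiv), 2,6-lutidine (2 equiv), 1,4-dioxane–H2O (3:1), rt
Reagents that add atoms: osmium tetroxide (oxygen donor, regenerated by NaIO4), O=[Os](=O)(=O)=O
Why: Lemieux–Johnson oxidation: the terminal alkene is dihydroxylated and the diol cleaved by periodate; the electron-poor C2–C3 bond of the pyranone does not react. The aldehyde is used without storage.

Step 14
Reactants: 23 2-{6-bromo-5,7-bis(methoxymethoxy)-3-[3,4-bis(methoxymethoxy)phenyl]-4-oxo-4H-chromen-8-yl}acetaldehyde
Product: 24 6-bromo-8-[(2R)-2-hydroxy-3-methylbut-3-en-1-yl]-5,7-bis(methoxymethoxy)-3-[3,4-bis(methoxymethoxy)phenyl]-4H-chromen-4-one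
Conditions: 2-bromopropene (2 equiv), CrCl2 (10 mol%), chiral valinol-derived 2-(oxazolin-2-yl)aryl methanesulfonamide ligand (11 mol%), Et3N (20 mol%), NiCl2(2,9-dimethyl-1,10-phenanthroline) (2 mol%), Mn powder (2 equiv), Cp2ZrCl2 (1.2 equiv), LiCl (2 equiv), MeCN, rt
Reagents that add atoms: 2-bromopropene, CC(Br)=C
Why: Catalytic asymmetric Nozaki–Hiyama–Kishi reaction: zerovalent nickel activates the alkenyl bromide, the isopropenyl group passes to chromium, and the ligand-bound alkenylchromium adds to the aldehyde; Mn returns chromium to the divalent state and Cp2ZrCl2 frees the alkoxide. The chiral ligand on chromium directs addition to the Si face and so sets (R) at C2''. The reagent is selective for aldehydes over the chromone carbonyl and the hindered aryl bromide.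

Step 15
Reactants: 24 6-bromo-8-[(2R)-2-hydroxy-3-methylbut-3-en-1-yl]-5,7-bis(methoxymethoxy)-3-[3,4-bis(methoxymethoxy)phenyl]-4H-chromen-4-one
Product: 25 8-[(2R)-2-hydroxy-3-methylbut-3-en-1-yl]-5,7-bis(methoxymethoxy)-3-[3,4-bis(methoxymethoxy)phenyl]-6-(3-methylbut-2-en-1-yl)-4H-chromen-4-one
Conditions: tributyl(3-methylbut-2-enyl)stannane (1.5 equiv), Pd(PPh3)4 (10 mol%), CuI (20 mol%), CsF (2 equiv), DMF, 80 °C
Reagents that add atoms: tributyl(3-methylbut-2-en-1-yl)stannane, CC(C)=CC[Sn](CCCC)(CCCC)CCCC
Why: Stille coupling with copper and fluoride promotion for the hindered C6–Br bond; reductive elimination at the less substituted allyl terminus gives the linear prenyl group. The free alcohol and the stereocentre are not affected.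

Step 16
Reactants: 25 8-[(2R)-2-hydroxy-3-methylbut-3-en-1-yl]-5,7-bis(methoxymethoxy)-3-[3,4-bis(methoxymethoxy)phenyl]-6-(3-methylbut-2-en-1-yl)-4H-chromen-4-one
Product: 26 3-(3,4-dihydroxyphenyl)-5,7-dihydroxy-8-[(2R)-2-hydroxy-3-methylbut-3-en-1-yl]-6-(3-methylbut-2-en-1-yl)-4H-chromen-4-one
Conditions: 3 M aq. HCl–MeOH (1:9), 40 °C, stopped at full conversion
Reagents that add atoms: none
Why: Acid-catalysed transacetalisation of the four aryl MOM ethers to dimethoxymethane; in dilute methanolic acid this is expected to be faster than protonation of the two alkenes, and C2'' is not involved.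

## Compound list

1 | phloroglucinol | Oc1cc(O)cc(O)c1 | starting material
2 | 3,5-bis(methoxymethoxy)phenol | COCOc1cc(O)cc(OCOC)c1 | intermediate
3 | 3,5-bis(methoxymethoxy)phenyl N-isopropylcarbamate | CC(C)NC(=O)Oc1cc(OCOC)cc(OCOC)c1 | intermediate
4 | 3,5-bis(methoxymethoxy)phenyl N-(tert-butyldimethylsilyl)-N-isopropylcarbamate (not isolated) | CC(C)N(C(=O)Oc1cc(OCOC)cc(OCOC)c1)[Si](C)(C)C(C)(C)C | intermediate
5 | 3,5-bis(methoxymethoxy)-2-(trimethylsilyl)phenyl N-(tert-butyldimethylsilyl)-N-isopropylcarbamate (not isolated) | CC(C)N(C(=O)Oc1cc(OCOC)cc(OCOC)c1[Si](C)(C)C)[Si](C)(C)C(C)(C)C | intermediate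
6 | 3,5-bis(methoxymethoxy)-2-(trimethylsilyl)phenyl N-isopropylcarbamate | CC(C)NC(=O)Oc1cc(OCOC)cc(OCOC)c1[Si](C)(C)C | intermediate
7 | 3,5-bis(methoxymethoxy)-2-(trimethylsilyl)phenol (not isolated) | COCOc1cc(O)c([Si](C)(C)C)c(OCOC)c1 | intermediate
8 | 3,5-bis(methoxymethoxy)-2-(trimethylsilyl)phenyl trifluoromethanesulfonate | COCOc1cc(OCOC)c([Si](C)(C)C)c(OS(=O)(=O)C(F)(F)F)c1 | intermediate
9 | 3,4-dihydroxyphenylacetic acid | O=C(O)Cc1ccc(O)c(O)c1 | starting material
10 | methyl 3,4-dihydroxyphenylacetate | COC(=O)Cc1ccc(O)c(O)c1 | intermediate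
11 | methyl [3,4-bis(methoxymethoxy)phenyl]acetate | COC(=O)Cc1ccc(OCOC)c(OCOC)c1 | intermediate
12 | methyl formate | COC=O | starting material
13 | sodium enolate of methyl 2-[3,4-bis(methoxymethoxy)phenyl]-3-oxopropanoate (not isolated) | COC(=O)C(=C[O-])c1ccc(OCOC)c(OCOC)c1.[Na+] | intermediate
14 | methyl (E)-2-[3,4-bis(methoxymethoxy)phenyl]-3-methoxyacrylate | CO/C=C(/C(=O)OC)c1ccc(OCOC)c(OCOC)c1 | intermediate
15 | (E)-2-[3,4-bis(methoxymethoxy)phenyl]-3-methoxyacrylic acid | CO/C=C(/C(=O)O)c1ccc(OCOC)c(OCOC)c1 | intermediate
16 | 3,5-bis(methoxymethoxy)benzyne (not isolated) | C1#CC(OCOC)=CC(OCOC)=C1 | intermediate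
17 | (E)-1-[2-hydroxy-4,6-bis(methoxymethoxy)phenyl]-2-[3,4-bis(methoxymethoxy)phenyl]-3-methoxyprop-2-en-1-one, as its cesium phenoxide (not isolated) | CO/C=C(/C(=O)c1c(O)cc(OCOC)cc1OCOC)c1ccc(OCOC)c(OCOC)c1 | intermediate
18 | 5,7-bis(methoxymethoxy)-3-[3,4-bis(methoxymethoxy)phenyl]-4H-chromen-4-one | COCOc1cc(OCOC)c2c(=O)c(-c3ccc(OCOC)c(OCOC)c3)coc2c1 | intermediate
19 | 8-iodo-5,7-bis(methoxymethoxy)-3-[3,4-bis(methoxymethoxy)phenyl]-4H-chromen-4-one | COCOc1cc(OCOC)c2c(=O)c(-c3ccc(OCOC)c(OCOC)c3)coc2c1I | intermediate
20 | 6-bromo-8-iodo-5,7-bis(methoxymethoxy)-3-[3,4-bis(methoxymethoxy)phenyl]-4H-chromen-4-one | COCOc1c(Br)c(OCOC)c2c(=O)c(-c3ccc(OCOC)c(OCOC)c3)coc2c1I | intermediate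
21 | 8-allyl-6-bromo-5,7-bis(methoxymethoxy)-3-[3,4-bis(methoxymethoxy)phenyl]-4H-chromen-4-one | C=CCc1c(OCOC)c(Br)c(OCOC)c2c(=O)c(-c3ccc(OCOC)c(OCOC)c3)coc12 | intermediate
22 | 6-bromo-8-(2,3-dihydroxypropyl)-5,7-bis(methoxymethoxy)-3-[3,4-bis(methoxymethoxy)phenyl]-4H-chromen-4-one, racemic (not isolated) | OCC(O)Cc1c(OCOC)c(Br)c(OCOC)c2c(=O)c(-c3ccc(OCOC)c(OCOC)c3)coc12 | intermediate
23 | 2-{6-bromo-5,7-bis(methoxymethoxy)-3-[3,4-bis(methoxymethoxy)phenyl]-4-oxo-4H-chromen-8-yl}acetaldehyde | O=CCc1c(OCOC)c(Br)c(OCOC)c2c(=O)c(-c3ccc(OCOC)c(OCOC)c3)coc12 | intermediate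
24 | 6-bromo-8-[(2R)-2-hydroxy-3-methylbut-3-en-1-yl]-5,7-bis(methoxymethoxy)-3-[3,4-bis(methoxymethoxy)phenyl]-4H-chromen-4-one | C=C(C)[C@H](O)Cc1c(OCOC)c(Br)c(OCOC)c2c(=O)c(-c3ccc(OCOC)c(OCOC)c3)coc12 | intermediate
25 | 8-[(2R)-2-hydroxy-3-methylbut-3-en-1-yl]-5,7-bis(methoxymethoxy)-3-[3,4-bis(methoxymethoxy)phenyl]-6-(3-methylbut-2-en-1-yl)-4H-chromen-4-one | C=C(C)[C@H](O)Cc1c(OCOC)c(CC=C(C)C)c(OCOC)c2c(=O)c(-c3ccc(OCOC)c(OCOC)c3)coc12 | intermediate
26 | 3-(3,4-dihydroxyphenyl)-5,7-dihydroxy-8-[(2R)-2-hydroxy-3-methylbut-3-en-1-yl]-6-(3-methylbut-2-en-1-yl)-4H-chromen-4-one | C=C(C)[C@H](O)Cc1c(O)c(CC=C(C)C)c(O)c2c(=O)c(-c3ccc(O)c(O)c3)coc12 | target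

## Step count and risks

Total: 16 steps. Longest linear sequence: 12 steps (steps 1–4 or steps 5–8, then steps 9–16).

**Step 9 (key step).** The aryl anion may be protonated before the acyl shift, which stops at O-arylation. The aryne may also be consumed by the electron-rich enol ether of 15, or the final addition–elimination may stall at the open ketone.
Fallback: the insertion and the ring closure are separated, both with known chemistry. Ester 11 is saponified to [3,4-bis(methoxymethoxy)phenyl]acetic acid F1. F1 is treated with 8 and CsF in THF at 125 °C, the established insertion for arylacetic acids, to give the deoxybenzoin 1-[2-hydroxy-4,6-bis(methoxymethoxy)phenyl]-2-[3,4-bis(methoxymethoxy)phenyl]ethan-1-one F2. Heating F2 with N,N-dimethylformamide dimethyl acetal supplies C2 by way of the enaminone 3-(dimethylamino)-1-[2-hydroxy-4,6-bis(methoxymethoxy)phenyl]-2-[3,4-bis(methoxymethoxy)phenyl]prop-2-en-1-one F3, which closes to 18, where the route is rejoined.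

**Step 14.** Facial selectivity may be poor with an unbranched aldehyde, and the aldehyde may be lost by enolisation and self-condensation during the slow catalytic cycle.
Fallback: aldehyde 23 is treated with isopropenylmagnesium bromide in THF at −78 °C to give the racemic alcohol 6-bromo-8-(2-hydroxy-3-methylbut-3-en-1-yl)-5,7-bis(methoxymethoxy)-3-[3,4-bis(methoxymethoxy)phenyl]-4H-chromen-4-one F4. Sharpless kinetic resolution (Ti(OiPr)4, L-(+)-diisopropyl tartrate, tert-butyl hydroperoxide, 0.6 equiv, CH2Cl2, −20 °C) should then epoxidise the (S) enantiomer to the epoxy alcohol 6-bromo-8-[(2S)-2-hydroxy-2-(2-methyloxiran-2-yl)ethyl]-5,7-bis(methoxymethoxy)-3-[3,4-bis(methoxymethoxy)phenyl]-4H-chromen-4-one F5 and leave 24, at the cost of half the material.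

**Step 15.** Oxidative addition at the C6–Br bond between two acetals may be slow, and the prenyl group may be delivered with allylic transposition.
Fallback: 24 is coupled under the same palladium conditions with allyltributylstannane, which transfers faster and has no regiochemical ambiguity, to give 6-allyl-8-[(2R)-2-hydroxy-3-methylbut-3-en-1-yl]-5,7-bis(methoxymethoxy)-3-[3,4-bis(methoxymethoxy)phenyl]-4H-chromen-4-one F6. Cross-metathesis of F6 with 2-methylbut-2-ene and the second-generation Grubbs catalyst [RuCl2(=CHPh)(H2IMes)(PCy3)] in CH2Cl2 at 40 °C converts allyl into prenyl and returns to 25; the hindered 1,1-disubstituted alkene of the C8 chain should stay out of the metathesis.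

**Step 16.** Protonation of either alkene may lead to ring closure by the freed C5 or C7 hydroxyl, and the allylic alcohol may ionise.
Fallback: the acetals are exchanged for silyl ethers without protic acid. Treatment of 25 with triethylsilyl triflate and 2,2'-bipyridyl in MeCN at 0 °C should give the pentakis(triethylsilyl) ether 8-[(2R)-3-methyl-2-(triethylsilyloxy)but-3-en-1-yl]-6-(3-methylbut-2-en-1-yl)-5,7-bis(triethylsilyloxy)-3-[3,4-bis(triethylsilyloxy)phenyl]-4H-chromen-4-one F7. Buffered fluoride (HF·pyridine in THF–pyridine, 0 °C) then gives 26.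

## Further compounds

F1 | step 9 | [3,4-bis(methoxymethoxy)phenyl]acetic acid | O=C(O)Cc1ccc(OCOC)c(OCOC)c1
F2 | step 9 | 1-[2-hydroxy-4,6-bis(methoxymethoxy)phenyl]-2-[3,4-bis(methoxymethoxy)phenyl]ethan-1-one | O=C(Cc1ccc(OCOC)c(OCOC)c1)c1c(O)cc(OCOC)cc1OCOC
F3 | step 9 | 3-(dimethylamino)-1-[2-hydroxy-4,6-bis(methoxymethoxy)phenyl]-2-[3,4-bis(methoxymethoxy)phenyl]prop-2-en-1-one | CN(C)C=C(C(=O)c1c(O)cc(OCOC)cc1OCOC)c1ccc(OCOC)c(OCOC)c1
F4 | step 14 | racemic 6-bromo-8-(2-hydroxy-3-methylbut-3-en-1-yl)-5,7-bis(methoxymethoxy)-3-[3,4-bis(methoxymethoxy)phenyl]-4H-chromen-4-one | C=C(C)C(O)Cc1c(OCOC)c(Br)c(OCOC)c2c(=O)c(-c3ccc(OCOC)c(OCOC)c3)coc12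
F5 | step 14 | 6-bromo-8-[(2S)-2-hydroxy-2-(2-methyloxiran-2-yl)ethyl]-5,7-bis(methoxymethoxy)-3-[3,4-bis(methoxymethoxy)phenyl]-4H-chromen-4-one | CC1(CO1)[C@@H](O)Cc1c(OCOC)c(Br)c(OCOC)c2c(=O)c(-c3ccc(OCOC)c(OCOC)c3)coc12
F6 | step 15 | 6-allyl-8-[(2R)-2-hydroxy-3-methylbut-3-en-1-yl]-5,7-bis(methoxymethoxy)-3-[3,4-bis(methoxymethoxy)phenyl]-4H-chromen-4-one | C=C(C)[C@H](O)Cc1c(OCOC)c(CC=C)c(OCOC)c2c(=O)c(-c3ccc(OCOC)c(OCOC)c3)coc12
F7 | step 16 | 8-[(2R)-3-methyl-2-(triethylsilyloxy)but-3-en-1-yl]-6-(3-methylbut-2-en-1-yl)-5,7-bis(triethylsilyloxy)-3-[3,4-bis(triethylsilyloxy)phenyl]-4H-chromen-4-one | C=C(C)[C@H](O[Si](CC)(CC)CC)Cc1c(O[Si](CC)(CC)CC)c(CC=C(C)C)c(O[Si](CC)(CC)CC)c2c(=O)c(-c3ccc(O[Si](CC)(CC)CC)c(O[Si](CC)(CC)CC)c3)coc12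
A1 | alternative 1 | 6-bromo-5,7-bis(methoxymethoxy)-3-[3,4-bis(methoxymethoxy)phenyl]-8-(3-methylbut-2-en-1-yl)-4H-chromen-4-one | CC(C)=CCc1c(OCOC)c(Br)c(OCOC)c2c(=O)c(-c3ccc(OCOC)c(OCOC)c3)coc12
A2 | alternative 1 | 6-bromo-8-{[(R)-3,3-dimethyloxiran-2-yl]methyl}-5,7-bis(methoxymethoxy)-3-[3,4-bis(methoxymethoxy)phenyl]-4H-chromen-4-one | CC1(C)[C@H](O1)Cc1c(OCOC)c(Br)c(OCOC)c2c(=O)c(-c3ccc(OCOC)c(OCOC)c3)coc12
A3 | alternative 2 | methyl 5-[3,4-bis(methoxymethoxy)phenyl]-2-[(2R)-2-(tert-butyldimethylsilyloxy)-3-methyl-1-(5-methylhex-4-enoyl)but-3-en-1-yl... ]-4-oxo-4H-pyran-3-carboxylate, that is the pyranone ester whose C2 chain is CH[CH2CH(OTBS)C(CH3)=CH2]–CO–CH2–CH2CH=C(CH3)2 | O=c1c(-c2ccc(OCOC)c(OCOC)c2)coc(C(C[C@@H](O[Si](C)(C)C(C)(C)C)C(C)=C)C(=O)CCC=C(C)C)c1C(=O)OC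
A4 | alternative 2 | 8-[(R)-2-(tert-butyldimethylsilyloxy)-3-methylbut-3-enyl]-5,7-dihydroxy-3-[3,4-bis(methoxymethoxy)phenyl]-6-(3-methylbut-2-enyl)chromen-4-one | C=C(C)[C@H](O[Si](C)(C)C(C)(C)C)Cc1c(O)c(CC=C(C)C)c(O)c2c(=O)c(-c3ccc(OCOC)c(OCOC)c3)coc12
A5 | alternative 3 | 2-{2-[3,4-bis(methoxymethoxy)phenyl]-2-oxoethoxy}-4,6-bis(methoxymethoxy)benzaldehyde | O=Cc1c(OCOC)cc(OCOC)cc1OCC(=O)c1ccc(OCOC)c(OCOC)c1
A6 | alternative 3 | racemic 3-hydroxy-5,7-bis(methoxymethoxy)-3-[3,4-bis(methoxymethoxy)phenyl]chroman-4-one | O=C1c2c(OCOC)cc(OCOC)cc2OCC1(O)c1ccc(OCOC)c(OCOC)c1
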